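If the impurity takes free catalyst one for one, the small correction to your hunch is a subtraction, and here is my quick number.

| flask | substrate | reagent | free catalyst | impurity | remark | time |
|---|---|---|---|---|---|---|
| north | 0.050 M | 0.055 M | 5 mM | 0.57 mM | run made earlier |  |
| north-east | 0.050 M | 0.055 M | 7.5 mM | 0.57 mM | run made earlier |  |
| ash | 0.050 M | 0.0550 M | 5.0 mM | 0.57 mM | a closed flask charged with all of it at once and left for 2.0 min | 2.0 min |
| alder | 0.050 M | 0.0550 M | 5.0 mM | 0.57 mM | one stirred flow tank at steady state, fed with the mixture as stated, mean residence time 2.0 min |  |
| elm | 0.050 M | 0.0550 M (fed, over 1.00 min) | 5.0 mM | 0.57 mM | all but reagent at the start; reagent goes in evenly over 1.00 min, the run ends at 2.0 min | 2.0 min |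
| cedar | 0.050 M (fed, over 1.00 min) | 0.0550 M | 5.0 mM | 0.57 mM | a stirred flask in which substrate is dosed at a steady rate over 1.00 min without added volume, worked up at 2.0 min | 2.0 min |

| run | time / s | product / % |
|---|---|---|
| north | 10.0 | 5 |
| north | 20.0 | 9 |
| north | 40.0 | 22 |
| north | 80.0 | 44 |
| north-east | 10.0 | 5 |
| north-east | 12.0 | 6 |

(scatter of a reading: 2 percentage points)

- the stated concentrations are those of everything mixed, before any reaction; amounts are the same in each set-up
- what was read earlier has a scatter of 2 percentage points, one standard deviation
- the feed brings no volume worth counting
- the earlier runs were made in a closed, stirred flask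

1. the set-up with the highest amount of product at the outlet or at the end, in percent of the substrate put in ("none" if the first two lie within 2 percentage points) (ash / alder / elm / cedar / none)
2. amount of product at the outlet or at the end, in percent of the substrate put in, ash
3. amount of product at the outlet or at the end, in percent of the substrate put in, alder
4. amount of product at the outlet or at the end, in percent of the substrate put in, elm
5. amount of product at the outlet or at the end, in percent of the substrate put in, cedar

Your forecast says “the rate appears independent of catalyst here”, and it names none as the best set-up.

| set-up | forecast | low end | high end |
|---|---|---|---|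
| ash | 64% | 56% | 70% |
| alder | 59% | 46% | 67% |
| elm | 63% | 50% | 69% |
| cedar | 62% | 50% | 69% |

I read the catalyst differently. Subtracting the impurity leaves 4.43 mM of working catalyst in the north run, and the north-east run should then go faster by a factor of 1.56. But its reading of 5% at 10.0 s, set beside the north run's 5%, carries a scatter of 2 percentage points on each, so those two readings can't separate equal rates from that factor.

The north run's last reading gives 16.1 s for the turn time, the time in which the working catalyst makes its own amount of product once, the inverse of the turnover frequency. Held for 2.0 min, that pace gives me 66.0% in ash, so on ash I stand close to your 64%; we differ on what the catalyst does.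

The flasks give 58.9% in ash, 48.0% in alder, 50.8% in elm and 50.9% in cedar, so the best is ash.

    substrate + free catalyst → catalyst intermediate A (k = 6.80 /M/s)
    reagent + catalyst intermediate A ⇌ catalyst intermediate B (K = 33.0 /M, k = 4.20 /M/s)
    catalyst intermediate B → released group + catalyst intermediate C (k = 0.790 /s)
    catalyst intermediate C → free catalyst + product (k = 0.250 /s)
    free catalyst + impurity → spent catalyst (k = 11000 /M/s)

Ash's result means a turn time of 18.1 s on average over 2.0 min, and my 16.1 s stands beside it as a reading from the north run at 80.0 s, with that reading's scatter. At 12.0 s, the north-east run without the scatter gives 7.26% and the same run at 5.0 mM of free catalyst gives 4.74%, which are turn times of 22.9 s and 22.4 s on average over those seconds. In ash, at the charged reagent and with the way back not counted, catalyst intermediate A's half-life by its forward step alone is 3.00 s, of like size to catalyst intermediate C's 2.8 s by its own step. Catalyst intermediate B's half-life by the step that makes catalyst intermediate C is shorter than both, at 0.88 s.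

The earlier runs and the new flask were computed for an exercise, and the scatter is random.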